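Numbering: dioxolane O1–O2–C3(CH3)(CH2CO2H)–C4H2–C5(CH3)(chain); chain C6H2–C7H(CH3)–C8H2–C9H2–C10H=C11H–C12H2–C13H2–C14H=C15H–Ph.
Retrosynthesis: ester hydrolysis; C10=C11 (Julia–Kocienski, the tail bought with its E-styrene); the ring at C4–C5 and C3–O2 in one cut; then C5–CH3 and the C10 oxygen back to (R)-citronellal.
Enabling feature: C4 is a bare CH2 between the two fully substituted peroxy carbons, so C5 with O1–O2 can be a ketone-derived peroxycarbenium ion and C3=C4 a 1,1-disubstituted alkene (methyl 3-methylbut-3-enoate) that attacks through its CH2 end and is then captured at C3 by O2.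
Forward: citronellal becomes a C5 methyl ketone with C10 masked as a silyl ether, then a silyl peroxyketal; the annulation builds the only ring; the diene tail is joined last so that no alkene in the chain can compete for the cation.
Stereochemistry: C7 from (R)-citronellal; C5 and C3 in the annulation under a confined chiral Brønsted acid (ion-pair control); C14=C15 bought as E, C10=C11 E from the Julia–Kocienski step.

Key step: step 7

Assumption: the sense of induction of the confined acid on a peroxycarbenium ion has no direct precedent; the acid is defined as the enantiomer that gives the 5R series.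

Step 1
Reactants: 1 (R)-citronellal [(3R)-3,7-dimethyloct-6-enal]
Product: 2 (4R)-4,8-dimethylnon-7-en-2-ol
Conditions: MeMgBr, Et2O, 0 °C; aq. NH4Cl
Reagents that add atoms: methylmagnesium bromide, C[Mg]Br
Why: Grignard addition to the aldehyde installs the C5 methyl group; the new carbinol centre is not controlled because it is oxidised away in step 4, and the C7 centre comes unchanged from 1.

Step 2
Reactants: 2 (4R)-4,8-dimethylnon-7-en-2-ol
Product: 4 (4R)-4-methylheptane-1,6-diol, via ozonide 3 (not isolated)
Conditions: O3, CH2Cl2, −78 °C; then NaBH4, MeOH, −78 °C to rt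
Reagents that add atoms: ozone, O=[O+][O-]
Why: Ozonolysis of the trisubstituted alkene with reductive NaBH4 work-up removes the isopropylidene terminus and leaves C10 as a primary alcohol.

Step 3
Reactants: 4 (4R)-4-methylheptane-1,6-diol
Product: 5 (4R)-7-{[tert-butyl(diphenyl)silyl]oxy}-4-methylheptan-2-ol
Conditions: t-BuPh2SiCl (1.05 equiv), imidazole, CH2Cl2, 0 °C
Reagents that add atoms: tert-butyl(chloro)diphenylsilane, CC(C)(C)[Si](Cl)(c1ccccc1)c1ccccc1
Why: Silyl ether formation with the bulky tert-butyldiphenylsilyl chloride is selective for the primary over the secondary hydroxyl.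

Step 4
Reactants: 5 (4R)-7-{[tert-butyl(diphenyl)silyl]oxy}-4-methylheptan-2-ol
Product: 6 (4R)-7-{[tert-butyl(diphenyl)silyl]oxy}-4-methylheptan-2-one
Conditions: DMP, CH2Cl2, rt
Reagents that add atoms: none
Why: Periodinane oxidation (DMP = 1,1,1-triacetoxy-1,1-dihydro-1,2-benziodoxol-3(1H)-one) of the secondary alcohol gives the methyl ketone under neutral conditions with no risk to the β-stereocentre.

Step 5
Reactants: 6 (4R)-7-{[tert-butyl(diphenyl)silyl]oxy}-4-methylheptan-2-one
Product: 8 tert-butyl{[(4R)-6-hydroperoxy-6-methoxy-4-methylheptyl]oxy}diphenylsilane, via dimethyl ketal 7 (not isolated)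
Conditions: HC(OMe)3, MeOH, cat. PPTS, rt; concentrate; then anhydrous H2O2 in Et2O, cat. PPTS, 0 °C
Reagents that add atoms: trimethyl orthoformate, COC(OC)OC; methanol, CO; hydrogen peroxide, OO
Why: Acid-catalysed ketalization followed by acid-catalysed exchange of one methoxy group for hydrogen peroxide through the oxocarbenium ion (perhydrolysis of a ketal) should give the methoxy hydroperoxide, whose new acetal centre is left uncontrolled because it becomes planar in step 7.

Step 6
Reactants: 8 tert-butyl{[(4R)-6-hydroperoxy-6-methoxy-4-methylheptyl]oxy}diphenylsilane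
Product: 9 tert-butyl{[(4R)-6-methoxy-4-methyl-6-(triethylsilylperoxy)heptyl]oxy}diphenylsilane
Conditions: Et3SiCl, imidazole, DMF, 0 °C
Reagents that add atoms: chlorotriethylsilane, CC[Si](Cl)(CC)CC
Why: O-Silylation of the hydroperoxide (silyl chloride and imidazole) caps the acidic OOH and installs the silyl group that is later expelled from oxygen when the ring closes.

Step 7
Reactants: 9 tert-butyl{[(4R)-6-methoxy-4-methyl-6-(triethylsilylperoxy)heptyl]oxy}diphenylsilane; 10 methyl 3-methylbut-3-enoate (3 equiv)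
Product: 13 methyl 2-[(3S,5R)-5-[(2R)-5-{[tert-butyl(diphenyl)silyl]oxy}-2-methylpentyl]-3,5-dimethyl-1,2-dioxolan-3-yl]acetate, via peroxycarbenium ion 11 (not isolated), via tertiary carbocation 12 (not isolated)
Conditions: IDPi acid [(ArO)2P(=NSO2CF3)]2NH, (ArO)2 = 3,3'-bis[3,5-bis(trifluoromethyl)phenyl]-1,1'-binaphthalene-2,2'-diolate (5 mol%, the enantiomer of the acid that gives (3S,5R)-13), CH2Cl2/pentane, −78 °C
Reagents that add atoms: none
Why: Proposed new method: the confined acid protonates the methoxy group of 9 to give peroxycarbenium ion 11 as a contact ion pair with its chiral anion, the CH2 terminus (C4) of alkene 10 adds to the cationic carbon C5 to make the C4–C5 bond and tertiary cation 12, and the silylperoxy oxygen O2 then captures C3 with release of Et3Si+ to methanol (Et3SiOMe, proton returned to the catalyst), so the dioxolane is closed around the new C4–C5 bond in one operation. The closest known reaction types are the SnCl4-mediated [3+2] annulation of triethylsilyl peroxyketals with 1,1-disubstituted alkenes, which gives the same ring constitution without absolute control, and asymmetric Mukaiyama aldol additions to methyl alkyl ketones under the same class of confined acid, in which the anion tells CH3 from CH2R on an oxocarbenium carbon. The only ring closed is the 1,2-dioxolane, by intermolecular C–C bond formation followed by five-membered collapse of an oxygen nucleophile on a free tertiary cation (5-exo-type, geometrically unconstrained). C5 (R) is controlled by the chiral counteranion, which leaves one face of planar 11 open to the alkene, the remote C7 centre being too far to interfere; C3 (S) is fixed when 12 collapses inside the same chiral pocket, which has to place CH2CO2CH3 trans to the C5 pentyl chain because the substrate itself offers little bias here. The step needs Markovnikov regioselectivity, secured by the 1,1-disubstituted alkene (only the tertiary cation forms, so C4 ends as the ring CH2), and chemoselectivity for the external alkene, secured by having no alkene in 9 and C10 masked as a silyl ether.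

Step 8
Reactants: 13 methyl 2-[(3S,5R)-5-[(2R)-5-{[tert-butyl(diphenyl)silyl]oxy}-2-methylpentyl]-3,5-dimethyl-1,2-dioxolan-3-yl]acetate
Product: 14 methyl 2-[(3S,5R)-5-[(2R)-5-hydroxy-2-methylpentyl]-3,5-dimethyl-1,2-dioxolan-3-yl]acetate
Conditions: HF·pyridine, THF/pyridine, 0 °C to rt
Reagents that add atoms: none
Why: Fluoride-driven desilylation of the primary silyl ether should proceed under buffered HF·pyridine, conditions that leave the dialkyl peroxide and the methyl ester untouched.

Step 9
Reactants: 14 methyl 2-[(3S,5R)-5-[(2R)-5-hydroxy-2-methylpentyl]-3,5-dimethyl-1,2-dioxolan-3-yl]acetate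
Product: 15 methyl 2-[(3S,5R)-3,5-dimethyl-5-[(2R)-2-methyl-5-oxopentyl]-1,2-dioxolan-3-yl]acetate
Conditions: DMP, CH2Cl2, 0 °C to rt
Reagents that add atoms: none
Why: Periodinane oxidation of the primary alcohol to the aldehyde is non-basic and does not touch the dialkyl peroxide.

Step 10
Reactants: 16 (4E)-5-phenylpent-4-en-1-ol
Product: 17 1-phenyl-5-{[(4E)-5-phenylpent-4-en-1-yl]sulfanyl}-1H-tetrazole
Conditions: 1-phenyl-1H-tetrazole-5-thiol, PPh3, DIAD, THF, 0 °C to rt
Reagents that add atoms: 1-phenyl-1H-tetrazole-5-thiol, Sc1nnnn1-c1ccccc1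
Why: Mitsunobu thioetherification of the primary alcohol with the acidic tetrazolethiol installs the sulfide with the E-styrene carried through unchanged.

Step 11
Reactants: 17 1-phenyl-5-{[(4E)-5-phenylpent-4-en-1-yl]sulfanyl}-1H-tetrazole
Product: 18 1-phenyl-5-{[(4E)-5-phenylpent-4-en-1-yl]sulfonyl}-1H-tetrazole
Conditions: (NH4)6Mo7O24·4H2O (10 mol%), 30% H2O2, EtOH, 0 °C to rt
Reagents that add atoms: hydrogen peroxide, OO
Why: Molybdate-catalysed oxidation with H2O2 takes the sulfide to the sulfone without epoxidising the styrene double bond.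

Step 12
Reactants: 18 1-phenyl-5-{[(4E)-5-phenylpent-4-en-1-yl]sulfonyl}-1H-tetrazole; 15 methyl 2-[(3S,5R)-3,5-dimethyl-5-[(2R)-2-methyl-5-oxopentyl]-1,2-dioxolan-3-yl]acetate
Product: 20 methyl 2-[(3S,5R)-3,5-dimethyl-5-[(2R,5E,9E)-2-methyl-10-phenyldeca-5,9-dien-1-yl]-1,2-dioxolan-3-yl]acetate, via potassium sulfonyl carbanion 19 (not isolated)
Conditions: 18, KN(SiMe3)2, DME, −60 °C; then 15, −60 °C to rt; aq. NH4Cl
Reagents that add atoms: none
Why: Julia–Kocienski olefination: addition of the metalated tetrazolyl sulfone to the aldehyde, Smiles rearrangement and anti elimination of SO2 and tetrazololate should give the C10=C11 alkene with E geometry (potassium counterion, DME), the pre-formed carbanion being consumed by the aldehyde faster than it can enolise the ester.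

Step 13
Reactants: 20 methyl 2-[(3S,5R)-3,5-dimethyl-5-[(2R,5E,9E)-2-methyl-10-phenyldeca-5,9-dien-1-yl]-1,2-dioxolan-3-yl]acetate
Product: 21 2-[(3S,5R)-3,5-dimethyl-5-[(2R,5E,9E)-2-methyl-10-phenyldeca-5,9-dien-1-yl]-1,2-dioxolan-3-yl]acetic acid
Conditions: LiOH, THF/H2O, 0 °C; then 1 M HCl to pH 3
Reagents that add atoms: lithium hydroxide, [Li+].[OH-]
Why: Saponification of the methyl ester with LiOH at 0 °C should outpace β-elimination of the peroxide and leaves the three stereocentres and both E alkenes unchanged.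

Compound list
1 | (R)-citronellal, (3R)-3,7-dimethyloct-6-enal | C[C@H](CCC=C(C)C)CC=O | starting material
2 | (4R)-4,8-dimethylnon-7-en-2-ol (both C2 epimers) | CC(O)C[C@H](C)CCC=C(C)C | intermediate
3 | 3-[(3R)-5-hydroxy-3-methylhexyl]-5,5-dimethyl-1,2,4-trioxolane (ozonide, not isolated) | CC(O)C[C@H](C)CCC1OOC(C)(C)O1 | intermediate
4 | (4R)-4-methylheptane-1,6-diol (both C6 epimers) | CC(O)C[C@H](C)CCCO | intermediate
5 | (4R)-7-{[tert-butyl(diphenyl)silyl]oxy}-4-methylheptan-2-ol | CC(O)C[C@H](C)CCCO[Si](c1ccccc1)(c1ccccc1)C(C)(C)C | intermediate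
6 | (4R)-7-{[tert-butyl(diphenyl)silyl]oxy}-4-methylheptan-2-one | CC(=O)C[C@H](C)CCCO[Si](c1ccccc1)(c1ccccc1)C(C)(C)C | intermediate
7 | tert-butyl{[(4R)-6,6-dimethoxy-4-methylheptyl]oxy}diphenylsilane (dimethyl ketal, not isolated) | COC(C)(OC)C[C@H](C)CCCO[Si](c1ccccc1)(c1ccccc1)C(C)(C)C | intermediate
8 | tert-butyl{[(4R)-6-hydroperoxy-6-methoxy-4-methylheptyl]oxy}diphenylsilane (both C6 epimers) | COC(C)(OO)C[C@H](C)CCCO[Si](c1ccccc1)(c1ccccc1)C(C)(C)C | intermediate
9 | tert-butyl{[(4R)-6-methoxy-4-methyl-6-(triethylsilylperoxy)heptyl]oxy}diphenylsilane (both C6 epimers) | COC(C)(OO[Si](CC)(CC)CC)C[C@H](C)CCCO[Si](c1ccccc1)(c1ccccc1)C(C)(C)C | intermediate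
10 | methyl 3-methylbut-3-enoate | C=C(C)CC(=O)OC | starting material
11 | peroxycarbenium ion from 9: [(4R)-7-{[tert-butyl(diphenyl)silyl]oxy}-4-methylheptan-2-ylidene](triethylsilyloxy)oxonium (not isolated) | CC(=[O+]O[Si](CC)(CC)CC)C[C@H](C)CCCO[Si](c1ccccc1)(c1ccccc1)C(C)(C)C | intermediate
12 | tertiary carbocation at C3 after C4–C5 bond formation, C5 and C7 configured as in 13 (not isolated) | C[C+](CC(=O)OC)C[C@](C)(OO[Si](CC)(CC)CC)C[C@H](C)CCCO[Si](c1ccccc1)(c1ccccc1)C(C)(C)C | intermediate
13 | methyl 2-[(3S,5R)-5-[(2R)-5-{[tert-butyl(diphenyl)silyl]oxy}-2-methylpentyl]-3,5-dimethyl-1,2-dioxolan-3-yl]acetate | C[C@H](CCCO[Si](c1ccccc1)(c1ccccc1)C(C)(C)C)C[C@]1(C)C[C@@](C)(CC(=O)OC)OO1 | intermediate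
14 | methyl 2-[(3S,5R)-5-[(2R)-5-hydroxy-2-methylpentyl]-3,5-dimethyl-1,2-dioxolan-3-yl]acetate | C[C@H](CCCO)C[C@]1(C)C[C@@](C)(CC(=O)OC)OO1 | intermediate
15 | methyl 2-[(3S,5R)-3,5-dimethyl-5-[(2R)-2-methyl-5-oxopentyl]-1,2-dioxolan-3-yl]acetate | C[C@H](CCC=O)C[C@]1(C)C[C@@](C)(CC(=O)OC)OO1 | intermediate
16 | (4E)-5-phenylpent-4-en-1-ol | OCCC/C=C/c1ccccc1 | starting material
17 | 1-phenyl-5-{[(4E)-5-phenylpent-4-en-1-yl]sulfanyl}-1H-tetrazole | c1ccccc1-n1nnnc1SCCC/C=C/c1ccccc1 | intermediate
18 | 1-phenyl-5-{[(4E)-5-phenylpent-4-en-1-yl]sulfonyl}-1H-tetrazole | O=S(=O)(CCC/C=C/c1ccccc1)c1nnnn1-c1ccccc1 | intermediate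
19 | potassium salt of the α-sulfonyl carbanion of 18 (not isolated) | [K+].O=S(=O)([CH-]CC/C=C/c1ccccc1)c1nnnn1-c1ccccc1 | intermediate
20 | methyl 2-[(3S,5R)-3,5-dimethyl-5-[(2R,5E,9E)-2-methyl-10-phenyldeca-5,9-dien-1-yl]-1,2-dioxolan-3-yl]acetate | C[C@H](CC/C=C/CC/C=C/c1ccccc1)C[C@]1(C)C[C@@](C)(CC(=O)OC)OO1 | intermediate
21 | 2-[(3S,5R)-3,5-dimethyl-5-[(2R,5E,9E)-2-methyl-10-phenyldeca-5,9-dien-1-yl]-1,2-dioxolan-3-yl]acetic acid | C[C@H](CC/C=C/CC/C=C/c1ccccc1)C[C@]1(C)C[C@@](C)(CC(=O)O)OO1 | target

Total step count: 13. Longest linear sequence: 11 steps (steps 1 to 9, 12 and 13).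

Steps most likely to fail

Step 7 (Proposed new method). What may go wrong: slow turnover of the acid after silyl transfer, fragmentation of the peroxycarbenium ion by 1,2-shift to oxygen, weak facial discrimination at C5, or closure at C3 in the unwanted sense. The fallback uses known chemistry and closes the ring at O2–C3 instead. It sets out from 9: SnCl4-mediated vinylogous Mukaiyama addition of [(1-methoxy-3-methylbuta-1,3-dien-1-yl)oxy]trimethylsilane through its γ-CH2 should give the silylperoxy enoate methyl (2E,7R)-10-{[tert-butyl(diphenyl)silyl]oxy}-3,5,7-trimethyl-5-(triethylsilylperoxy)dec-2-enoate F1. Brief Bu4NF/AcOH at 0 °C should free the hydroperoxide methyl (2E,7R)-10-{[tert-butyl(diphenyl)silyl]oxy}-5-hydroperoxy-3,5,7-trimethyldec-2-enoate F2. Et2NH in CF3CH2OH should then close the ring by 5-exo-trig oxa-Michael addition and come back to the route at 13. Because C7 is fixed, every stereoisomer is a diastereomer and is to be separated by preparative HPLC; the C3 epimer can be recycled by renewed exposure to the base (retro-Michael and re-closure).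

Step 5. What may go wrong: exchange of both methoxy groups (geminal dihydroperoxide) or hydrolysis back to the ketone by traces of water. The fallback sets out from 6: Wittig methylenation (Ph3PCH3Br, KOC(CH3)3, THF) should give the alkene tert-butyl{[(4R)-4,6-dimethylhept-6-en-1-yl]oxy}diphenylsilane F3. Ozonolysis in CH2Cl2/CH3OH at −78 °C, in which methanol traps the carbonyl oxide formed on the disubstituted carbon, should come back to the route at 8.

Step 12. What may go wrong: erosion of E selectivity in the addition and elimination sequence, or base-induced β-elimination of the peroxide through the ester enolate. The fallback sets out from 15: Wittig methylenation (Ph3P=CH2, THF, −78 °C) should give the terminal alkene methyl 2-[(3S,5R)-3,5-dimethyl-5-[(2R)-2-methylhex-5-en-1-yl]-1,2-dioxolan-3-yl]acetate F4. Cross-metathesis with commercial (1E)-hexa-1,5-dien-1-ylbenzene (second-generation Grubbs catalyst, CH2Cl2, 40 °C) should come back to the route at 20, the minor Z isomer being removed on AgNO3-impregnated silica.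

Further compounds
F1 | step 7 | methyl (2E,7R)-10-{[tert-butyl(diphenyl)silyl]oxy}-3,5,7-trimethyl-5-(triethylsilylperoxy)dec-2-enoate (both C5 epimers) | COC(=O)/C=C(\C)CC(C)(OO[Si](CC)(CC)CC)C[C@H](C)CCCO[Si](c1ccccc1)(c1ccccc1)C(C)(C)C
F2 | step 7 | methyl (2E,7R)-10-{[tert-butyl(diphenyl)silyl]oxy}-5-hydroperoxy-3,5,7-trimethyldec-2-enoate (both C5 epimers) | COC(=O)/C=C(\C)CC(C)(OO)C[C@H](C)CCCO[Si](c1ccccc1)(c1ccccc1)C(C)(C)C
F3 | step 5 | tert-butyl{[(4R)-4,6-dimethylhept-6-en-1-yl]oxy}diphenylsilane | C=C(C)C[C@H](C)CCCO[Si](c1ccccc1)(c1ccccc1)C(C)(C)C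
F4 | step 12 | methyl 2-[(3S,5R)-3,5-dimethyl-5-[(2R)-2-methylhex-5-en-1-yl]-1,2-dioxolan-3-yl]acetate | C[C@H](CCC=C)C[C@]1(C)C[C@@](C)(CC(=O)OC)OO1
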